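**Retrosynthetic overview**

1. Locants follow prostanoid numbering (C1 = ester carbon, ring = C8–C12, C9 = ketone, C10 = C–Cl, C12 = acetoxy carbon). The last bond made is the C12 O–acetyl bond, by acetylation of chlorovulone II.
2. Key disconnection: the C8–C9 bond of the cyclopentenone (ring C8–C9–C10–C11–C12), made by Rh(I)-catalysed syn-hydroacylation of a C7≡C8 alkyne by a C9 aldehyde. The enabling feature is that the C7–H lies cis to the C9 carbonyl across the exocyclic C7=C8 bond and C8 is 1,5 to C9 through C10=C11 and the quaternary C12, so the ring is the retron of a 5-alkynal cis-hydroacylation that also sets the 7E geometry.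
3. The (E)-2-chloroenal is stored in a temporary ring that is not in the target, a 2,5-dihydrofuran-2-ol (lactol, O12–C9 bond). It locks C10=C11 cis, and both C9 epimers open to the same aldehyde. It derives from a 3-chlorobutenolide, from a 3-stannylbutenolide, from syn-hydrostannation/lactonisation of a 4-hydroxy-2-ynoate.
4. C12, the only stereocentre, comes from Sharpless epoxidation of a (Z)-3-alkynyl allylic alcohol followed by epoxy chloride fragmentation to the tertiary propargylic alcohol. C13–C20 come from (Z)-oct-2-enyl bromide plus propargyl alcohol; C1–C6 are attached by Sonogashira coupling with methyl (E)-6-iodohex-5-enoate.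
5. Ring order: the temporary oxacycle (butenolide, then lactol) first; the cyclopentenone last, formed in the same step that opens the oxacycle.

Key step: step 14

Remark: compounds 1, 3, 7 and 18 are taken as commercially available.

**Route**

Step 1
Reactants: 1 (2Z)-oct-2-en-1-ol
Product: 2 (2Z)-1-bromooct-2-ene
Conditions: CBr4, PPh3, CH2Cl2, 0 °C
Reagents that add atoms: carbon tetrabromide, BrC(Br)(Br)Br
Why: Appel bromination replaces the primary allylic OH by SN2 at C1 under neutral conditions, so the Z double bond should stay untouched.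

Step 2
Reactants: 2 (2Z)-1-bromooct-2-ene; 3 prop-2-yn-1-ol
Product: 4 (5Z)-undec-5-en-2-yn-1-ol
Conditions: CuI (10 mol%), NaI (10 mol%), K2CO3, DMF, rt
Reagents that add atoms: none
Why: Copper(I)-catalysed coupling of a terminal alkyne with a primary allylic bromide (substitution at the CH2Br carbon) should give the skipped enyne without moving the Z-alkene.

Step 3
Reactants: 4 (5Z)-undec-5-en-2-yn-1-ol
Product: 6 (2Z,5Z)-3-iodoundeca-2,5-dien-1-ol, via cyclic alkenylaluminate 5 (not isolated)
Conditions: Red-Al (1.5 equiv), THF, 0 °C to rt; then I2, −78 to 0 °C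
Reagents that add atoms: iodine, II
Why: Hydroxyl-directed trans-hydroalumination of the propargylic alcohol places H on C2 and Al on C3 in a five-membered O–Al chelate, and iodinolysis with retention should give the (Z)-3-iodoallylic alcohol.

Step 4
Reactants: 6 (2Z,5Z)-3-iodoundeca-2,5-dien-1-ol; 7 ethynyl(trimethyl)silane
Product: 8 (2Z,5Z)-3-[(trimethylsilyl)ethynyl]undeca-2,5-dien-1-ol
Conditions: PdCl2(PPh3)2 (3 mol%), CuI (6 mol%), Et3N, THF, rt
Reagents that add atoms: none
Why: Sonogashira coupling proceeds with retention at the vinyl iodide, so the alkynyl group should end up cis to CH2OH.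

Step 5
Reactants: 8 (2Z,5Z)-3-[(trimethylsilyl)ethynyl]undeca-2,5-dien-1-ol
Product: 9 [(2R,3S)-3-[(2Z)-oct-2-en-1-yl]-3-[(trimethylsilyl)ethynyl]oxiran-2-yl]methanol
Conditions: Ti(OiPr)4 (0.2 equiv), D-(−)-diethyl tartrate (0.25 equiv), t-BuOOH (2 equiv, in decane), 4 Å MS, CH2Cl2, −20 °C
Reagents that add atoms: tert-butyl hydroperoxide, CC(C)(C)OO
Why: Sharpless asymmetric epoxidation is directed by the allylic OH, so only the C2=C3 alkene reacts, and D-(−)-tartrate (the series that gives 2R epoxides) delivers oxygen to the face that sets the future C12 configuration.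

Step 6
Reactants: 9 [(2R,3S)-3-[(2Z)-oct-2-en-1-yl]-3-[(trimethylsilyl)ethynyl]oxiran-2-yl]methanol
Product: 10 (2S,3S)-2-(chloromethyl)-3-[(2Z)-oct-2-en-1-yl]-3-[(trimethylsilyl)ethynyl]oxirane
Conditions: PPh3, CCl4, NaHCO3, reflux
Reagents that add atoms: carbon tetrachloride, ClC(Cl)(Cl)Cl
Why: Appel chlorination of the primary alcohol under near-neutral conditions should leave the epoxide and both stereocentres intact (the descriptor at C2 changes only through CIP priorities).

Step 7
Reactants: 10 (2S,3S)-2-(chloromethyl)-3-[(2Z)-oct-2-en-1-yl]-3-[(trimethylsilyl)ethynyl]oxirane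
Product: 12 methyl (4R,6Z)-4-hydroxy-4-[(trimethylsilyl)ethynyl]dodec-6-en-2-ynoate, via dilithio alkynolate 11 (not isolated)
Conditions: n-BuLi (3.1 equiv), THF, −78 to −30 °C; then ClCO2Me (1.05 equiv), −78 °C; aq. NH4Cl
Reagents that add atoms: methyl chloroformate, COC(Cl)=O
Why: Base-induced fragmentation of a 2,3-epoxy chloride (deprotonation at CH2Cl, eliminative epoxide opening, loss of LiCl) should give the tertiary propargylic alkoxide/acetylide without breaking the C–O bond of the stereocentre, and the acetylide carbon should be acylated faster than the hindered tertiary alkoxide.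

Step 8
Reactants: 12 methyl (4R,6Z)-4-hydroxy-4-[(trimethylsilyl)ethynyl]dodec-6-en-2-ynoate
Product: 14 (5R)-5-[(2Z)-oct-2-en-1-yl]-3-(tributylstannyl)-5-[(trimethylsilyl)ethynyl]furan-2(5H)-one, via stannyl hydroxy enoate 13 (not isolated)
Conditions: Bu3SnH (1.1 equiv, slow addition), Pd(PPh3)4 (3 mol%), THF, 0 °C to rt; then PPTS (cat.), CH2Cl2, rt
Reagents that add atoms: tributyltin hydride, CCCC[SnH](CCCC)CCCC
Why: Pd(0)-catalysed hydrostannation of an ynoate is a syn addition with tin α to the ester, so the ester should lie cis to the carbinol carbon and lactonise to the butenolide, the electron-poor ynoate reacting much faster than the silylalkyne.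

Step 9
Reactants: 14 (5R)-5-[(2Z)-oct-2-en-1-yl]-3-(tributylstannyl)-5-[(trimethylsilyl)ethynyl]furan-2(5H)-one
Product: 15 (5R)-3-chloro-5-[(2Z)-oct-2-en-1-yl]-5-[(trimethylsilyl)ethynyl]furan-2(5H)-one
Conditions: CuCl2 (2.5 equiv), THF, 0 °C to rt
Reagents that add atoms: copper(II) chloride, Cl[Cu]Cl
Why: Copper(II) chloride halodestannylation of an alkenylstannane (Sn-to-Cu transmetalation, then C–Cl formation with retention) should replace tin by chlorine at C3 without touching the other π bonds.

Step 10
Reactants: 15 (5R)-3-chloro-5-[(2Z)-oct-2-en-1-yl]-5-[(trimethylsilyl)ethynyl]furan-2(5H)-one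
Product: 16 (5R)-3-chloro-5-ethynyl-5-[(2Z)-oct-2-en-1-yl]furan-2(5H)-one
Conditions: TBAF (1.1 equiv), AcOH (1.2 equiv), THF, 0 °C
Reagents that add atoms: none
Why: Buffered fluoride protodesilylation cleaves only the C(sp)–Si bond, and the butenolide, which has no γ-hydrogen, should not enolise.

Step 11
Reactants: 16 (5R)-3-chloro-5-ethynyl-5-[(2Z)-oct-2-en-1-yl]furan-2(5H)-one
Product: 17 (2RS,5R)-3-chloro-5-ethynyl-5-[(2Z)-oct-2-en-1-yl]-2,5-dihydrofuran-2-ol
Conditions: DIBAL-H (1.3 equiv), CH2Cl2, −78 °C; Rochelle salt work-up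
Reagents that add atoms: none
Why: DIBAL-H reduction of a lactone stops at the lactol at −78 °C because the aluminium hemiacetal is stable, and it is placed before the methyl ester side chain is introduced.

Step 12
Reactants: 18 methyl hex-5-ynoate
Product: 20 methyl (5E)-6-iodohex-5-enoate, via alkenylzirconocene 19 (not isolated)
Conditions: Cp2Zr(H)Cl (1.2 equiv), CH2Cl2, rt; then I2, 0 °C
Reagents that add atoms: iodine, II
Why: Hydrozirconation of the terminal alkyne is a syn addition with Zr at the terminal carbon, and iodinolysis with retention should give the (E)-vinyl iodide.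

Step 13
Reactants: 17 (2RS,5R)-3-chloro-5-ethynyl-5-[(2Z)-oct-2-en-1-yl]-2,5-dihydrofuran-2-ol; 20 methyl (5E)-6-iodohex-5-enoate
Product: 21 methyl (5E)-8-[(2R,5RS)-4-chloro-5-hydroxy-2-[(2Z)-oct-2-en-1-yl]-2,5-dihydrofuran-2-yl]oct-5-en-7-ynoate
Conditions: Pd(PPh3)4 (5 mol%), CuI (10 mol%), Et3N, THF (degassed), rt
Reagents that add atoms: none
Why: Sonogashira coupling joins the terminal alkyne and the (E)-vinyl iodide with retention, and the vinyl C–Cl bond and the lactol should be inert to Pd(0)/Cu(I)/Et3N at room temperature.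

Step 14
Reactants: 21 methyl (5E)-8-[(2R,5RS)-4-chloro-5-hydroxy-2-[(2Z)-oct-2-en-1-yl]-2,5-dihydrofuran-2-yl]oct-5-en-7-ynoate
Product: 23 methyl (5E,7E,12R,14Z)-10-chloro-12-hydroxy-9-oxoprosta-5,7,10,14-tetraen-1-oate (chlorovulone II), via ring-opened hydroxy enal 22 (not isolated)
Conditions: [Rh(dppe)]2(BF4)2 (5 mol%), acetone (degassed, 0.02 M), 25 to 50 °C
Reagents that add atoms: none
Why: Proposed new method: lactol 21 (both C9 epimers) is in ring–chain equilibrium with the (E)-γ-hydroxy-α-chloroenal 22, whose C9–H adds oxidatively to cationic Rh(I); the acyl–Rh–H then adds syn across the chelated C7≡C8 triple bond (H to C7, Rh to C8) to give a six-membered acyl(alkenyl)rhodacycle, and C–C reductive elimination forms the C8–C9 bond and frees Rh(I), while the equilibrium keeps supplying 22 so that both epimers converge on one product. The closest known reaction types are the Rh(I)/dppe-catalysed intramolecular cis-hydroacylation of 5-alkynals to (E)-α-alkylidenecyclopentanones and Rh-catalysed C–H activation of aldoses through their open-chain aldehyde form; what is new is that a lactol feeds the hydroacylation and that the tether is a 2-chloroenal. The cyclopentenone (C8–C9–C10–C11–C12) closes in a formal 5-exo-dig mode through the six-membered rhodacycle, the 6-endo alternative needing a seven-membered one. No new stereocentre is created: the 7E geometry of the new C7=C8 bond is dictated by the syn addition of H and acyl, the 5E bond is carried in from 20, and C12 is not touched. The step needs the alkyne to win over the C5=C6 and C14=C15 alkenes (only C8 can be reached in a six-membered chelate), hydroacylation to win over decarbonylation (chelating dppe, tethered alkyne, mild temperature) and the C10=C11 cis geometry to survive, which the substrate secures because any unreacted open form recloses to the lactol. The quaternary C12 carries no hydrogen, so the lactol cannot dehydrate to a furan, and the gem-disubstitution holds the two reacting ends together.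

Step 15
Reactants: 23 methyl (5E,7E,12R,14Z)-10-chloro-12-hydroxy-9-oxoprosta-5,7,10,14-tetraen-1-oate
Product: 24 methyl (5E,7E,12R,14Z)-12-acetoxy-10-chloro-9-oxoprosta-5,7,10,14-tetraen-1-oate
Conditions: Ac2O, DMAP, Et3N, CH2Cl2, 0 °C to rt
Reagents that add atoms: acetic anhydride, CC(=O)OC(C)=O
Why: DMAP-catalysed acylation of the tertiary alcohol does not break the C12–O bond, so the acetate should form with the configuration unchanged.

**Compound list**

1 | (2Z)-oct-2-en-1-ol | CCCCC/C=C\CO | starting material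
2 | (2Z)-1-bromooct-2-ene | CCCCC/C=C\CBr | intermediate
3 | prop-2-yn-1-ol | OCC#C | starting material
4 | (5Z)-undec-5-en-2-yn-1-ol | CCCCC/C=C\CC#CCO | intermediate
5 | cyclic alkenylaluminate: sodium 2,2-bis(2-methoxyethoxy)-3-[(2Z)-oct-2-en-1-yl]-2,5-dihydro-1,2-oxaaluminol-2-uide | [Na+].CCCCC/C=C\CC1=CCO[Al-]1(OCCOC)OCCOC | intermediate
6 | (2Z,5Z)-3-iodoundeca-2,5-dien-1-ol | CCCCC/C=C\C/C(I)=C/CO | intermediate
7 | ethynyl(trimethyl)silane | C#C[Si](C)(C)C | starting material
8 | (2Z,5Z)-3-[(trimethylsilyl)ethynyl]undeca-2,5-dien-1-ol | CCCCC/C=C\C/C(C#C[Si](C)(C)C)=C/CO | intermediate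
9 | [(2R,3S)-3-[(2Z)-oct-2-en-1-yl]-3-[(trimethylsilyl)ethynyl]oxiran-2-yl]methanol | CCCCC/C=C\C[C@@]1(C#C[Si](C)(C)C)O[C@@H]1CO | intermediate
10 | (2S,3S)-2-(chloromethyl)-3-[(2Z)-oct-2-en-1-yl]-3-[(trimethylsilyl)ethynyl]oxirane | CCCCC/C=C\C[C@@]1(C#C[Si](C)(C)C)O[C@@H]1CCl | intermediate
11 | dilithio alkynolate: O,C-dilithio derivative of (3R,5Z)-3-[(trimethylsilyl)ethynyl]undec-5-en-1-yn-3-ol | CCCCC/C=C\C[C@@](C#C[Si](C)(C)C)(O[Li])C#C[Li] | intermediate
12 | methyl (4R,6Z)-4-hydroxy-4-[(trimethylsilyl)ethynyl]dodec-6-en-2-ynoate | CCCCC/C=C\C[C@@](C#C[Si](C)(C)C)(O)C#CC(=O)OC | intermediate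
13 | methyl (2E,4R,6Z)-4-hydroxy-2-(tributylstannyl)-4-[(trimethylsilyl)ethynyl]dodeca-2,6-dienoate | CCCCC/C=C\C[C@@](C#C[Si](C)(C)C)(O)/C=C(\C(=O)OC)[Sn](CCCC)(CCCC)CCCC | intermediate
14 | (5R)-5-[(2Z)-oct-2-en-1-yl]-3-(tributylstannyl)-5-[(trimethylsilyl)ethynyl]furan-2(5H)-one | CCCCC/C=C\C[C@@]1(C#C[Si](C)(C)C)OC(=O)C(=C1)[Sn](CCCC)(CCCC)CCCC | intermediate
15 | (5R)-3-chloro-5-[(2Z)-oct-2-en-1-yl]-5-[(trimethylsilyl)ethynyl]furan-2(5H)-one | CCCCC/C=C\C[C@@]1(C#C[Si](C)(C)C)OC(=O)C(Cl)=C1 | intermediate
16 | (5R)-3-chloro-5-ethynyl-5-[(2Z)-oct-2-en-1-yl]furan-2(5H)-one | CCCCC/C=C\C[C@@]1(C#C)OC(=O)C(Cl)=C1 | intermediate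
17 | (2RS,5R)-3-chloro-5-ethynyl-5-[(2Z)-oct-2-en-1-yl]-2,5-dihydrofuran-2-ol | CCCCC/C=C\C[C@@]1(C#C)OC(O)C(Cl)=C1 | intermediate
18 | methyl hex-5-ynoate | COC(=O)CCCC#C | starting material
19 | alkenylzirconocene: methyl (5E)-6-[chlorobis(cyclopentadienyl)zirconio]hex-5-enoate | COC(=O)CCC/C=C/[Zr](Cl)(C1C=CC=C1)C1C=CC=C1 | intermediate
20 | methyl (5E)-6-iodohex-5-enoate | COC(=O)CCC/C=C/I | intermediate
21 | methyl (5E)-8-[(2R,5RS)-4-chloro-5-hydroxy-2-[(2Z)-oct-2-en-1-yl]-2,5-dihydrofuran-2-yl]oct-5-en-7-ynoate | CCCCC/C=C\C[C@@]1(C#C/C=C/CCCC(=O)OC)OC(O)C(Cl)=C1 | intermediate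
22 | ring-opened hydroxy enal: methyl (5E,9R,10E)-11-chloro-9-hydroxy-9-[(2Z)-oct-2-en-1-yl]-12-oxododeca-5,10-dien-7-ynoate | CCCCC/C=C\C[C@@](C#C/C=C/CCCC(=O)OC)(O)/C=C(/Cl)C=O | intermediate
23 | methyl (5E,7E,12R,14Z)-10-chloro-12-hydroxy-9-oxoprosta-5,7,10,14-tetraen-1-oate (chlorovulone II) | CCCCC/C=C\C[C@@]1(O)C=C(Cl)C(=O)/C1=C/C=C/CCCC(=O)OC | intermediate
24 | methyl (5E,7E,12R,14Z)-12-acetoxy-10-chloro-9-oxoprosta-5,7,10,14-tetraen-1-oate | CCCCC/C=C\C[C@@]1(OC(C)=O)C=C(Cl)C(=O)/C1=C/C=C/CCCC(=O)OC | target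

**Step count and risks**

Total step count: 15. Longest linear sequence: 14 steps (steps 1–11 and 13–15; step 12 is the one-step side branch).

Steps most likely to fail:

Step 14 (Proposed new method). What may go wrong: ring opening of the lactol may be too slow for the catalyst lifetime; the lactol may be dehydrogenated to the butenolide with transfer of hydrogen to the alkyne; the acyl–rhodium hydride may decarbonylate; the ring-opened enal may isomerise from cis to trans and then be unable to cyclise. The fallback uses only known chemistry, sets out from 21 and comes back at 24. Reduction of 21 with NaBH4 in MeOH at 0 °C should give the (E)-chloro diol F1. TESCl/imidazole should silylate only the primary hydroxyl to give the triethylsilyl ether F2. Ac2O/DMAP/Et3N should acetylate the tertiary hydroxyl to give the acetate F3. Swern conditions, which cleave and oxidise a primary triethylsilyl ether directly, should give the open-chain acetoxy enal F4. F4 is a conventional 5-alkynal, and the established Rh(I)/dppe cis-hydroacylation in acetone should close it straight to 24.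

Step 7. What may go wrong: acylation at the tertiary alkoxide oxygen in competition with the acetylide carbon; nucleophilic attack of n-butyllithium on the alkynyl epoxide; incomplete second elimination. The fallback sets out from 10 and comes back at 12. Fragmentation with the non-nucleophilic base LDA (3.5 equiv, THF, −78 to −30 °C) and aqueous quench should allow isolation of the diynol F5. Double deprotonation with EtMgBr and carboxylation with CO2, which cannot O-acylate irreversibly, should give the hydroxy ynoic acid F6. Esterification with trimethylsilyldiazomethane in MeOH/toluene should give 12.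

Step 9. What may go wrong: oxidative homocoupling of the alkenylcopper intermediate or protodestannylation instead of C–Cl bond formation. The fallback introduces chlorine by a different logic, sets out from 14 and comes back at 15. Protodestannylation with HCl in ether should give the plain butenolide F7. Nucleophilic epoxidation (NaOCl, pyridine, 0 °C), which is selective for the electron-poor C3=C4 bond, should give the epoxy lactone F8. Opening with HCl at the carbon α to the carbonyl (also the less hindered one) should give the chlorohydrin F9. MsCl/Et3N should give the mesylate F10, which should undergo base-induced elimination in the same flask to give 15.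

Further compounds

F1 | step 14 | methyl (5E,9R,10E)-11-chloro-9,12-dihydroxy-9-[(2Z)-oct-2-en-1-yl]dodeca-5,10-dien-7-ynoate | CCCCC/C=C\C[C@@](C#C/C=C/CCCC(=O)OC)(O)/C=C(/Cl)CO
F2 | step 14 | methyl (5E,9R,10E)-11-chloro-9-hydroxy-9-[(2Z)-oct-2-en-1-yl]-12-[(triethylsilyl)oxy]dodeca-5,10-dien-7-ynoate | CCCCC/C=C\C[C@@](C#C/C=C/CCCC(=O)OC)(O)/C=C(/Cl)CO[Si](CC)(CC)CC
F3 | step 14 | methyl (5E,9R,10E)-9-acetoxy-11-chloro-9-[(2Z)-oct-2-en-1-yl]-12-[(triethylsilyl)oxy]dodeca-5,10-dien-7-ynoate | CCCCC/C=C\C[C@@](C#C/C=C/CCCC(=O)OC)(OC(C)=O)/C=C(/Cl)CO[Si](CC)(CC)CC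
F4 | step 14 | methyl (5E,9R,10E)-9-acetoxy-11-chloro-9-[(2Z)-oct-2-en-1-yl]-12-oxododeca-5,10-dien-7-ynoate | CCCCC/C=C\C[C@@](C#C/C=C/CCCC(=O)OC)(OC(C)=O)/C=C(/Cl)C=O
F5 | step 7 | (3R,5Z)-3-[(trimethylsilyl)ethynyl]undec-5-en-1-yn-3-ol | CCCCC/C=C\C[C@@](C#C[Si](C)(C)C)(O)C#C
F6 | step 7 | (4R,6Z)-4-hydroxy-4-[(trimethylsilyl)ethynyl]dodec-6-en-2-ynoic acid | CCCCC/C=C\C[C@@](C#C[Si](C)(C)C)(O)C#CC(O)=O
F7 | step 9 | (5R)-5-[(2Z)-oct-2-en-1-yl]-5-[(trimethylsilyl)ethynyl]furan-2(5H)-one | CCCCC/C=C\C[C@@]1(C#C[Si](C)(C)C)OC(=O)C=C1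
F8 | step 9 | 3,4-epoxide of F7 (3,6-dioxabicyclo[3.1.0]hexan-2-one, quaternary carbon as in 14, mixture of epoxide diastereomers) | CCCCC/C=C\C[C@@]1(C#C[Si](C)(C)C)OC(=O)C2OC12
F9 | step 9 | 3-chloro-4-hydroxy-5-[(2Z)-oct-2-en-1-yl]-5-[(trimethylsilyl)ethynyl]oxolan-2-one (quaternary carbon as in 14, diastereomer mixture) | CCCCC/C=C\C[C@@]1(C#C[Si](C)(C)C)OC(=O)C(Cl)C1O
F10 | step 9 | 4-O-methanesulfonate of F9 | CCCCC/C=C\C[C@@]1(C#C[Si](C)(C)C)OC(=O)C(Cl)C1OS(C)(=O)=O
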